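**Plan**
- Numbering: side-chain carbons run C1′ (benzylic) to C17′ (CH3); the carbinol is C15′ (S) and the alkene is C8′=C9′ (Z).
- Retrosynthesis cuts, in order: the two aryl O–Si bonds (phenol masks); the C2′–C3′ CH2–CH2 bond, giving a 2-arylethyl unit and the complete C15 chain; the C8′=C9′ alkene (two terminal alkenes); the C13′–C14′ bond (Grignard reagent plus epoxide).
- Enabling feature: the resorcinol ring sits two carbons from C2′, so C1′=C2′ can be a vinylarene. 9-BBN places boron on C2′, and a Pd alkyl–alkyl Suzuki coupling with the primary bromide at C3′ completes a one-pot anti-Markovnikov hydroalkylation by a two-electron path that leaves the Z-alkene and the free carbinol alone.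
- Forward order: the chain (epoxide opening, then Z-selective cross-metathesis) and the arene (silylation, then methylenation) are made separately, joined in the key step and desilylated; no ring is formed.
- Stereochemistry: C15′ comes unchanged from (S)-1,2-epoxybutane (attack at its CH2); the Z geometry comes from catalyst control in the cross-metathesis.

Key step: step 5

Remark on the chemistry: 2 is taken as the commercial THF solution, and the step 2 catalyst is the commercial cyclometalated Z-selective ruthenium–NHC nitrato complex.

**Step 1**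
Reactants: 1 (S)-1,2-epoxybutane; 2 hex-5-enylmagnesium bromide
Product: 3 (S)-dec-9-en-3-ol
Conditions: CuI (10 mol%), THF, −40 → 0 °C; H2O quench
Reagents that add atoms: none
Why: Copper-catalysed Grignard opening of a terminal epoxide proceeds by SN2 attack at the unsubstituted CH2 of 1, so the C–O stereocentre is not touched and becomes the (S)-carbinol of 3 unchanged.

**Step 2**
Reactants: 3 (S)-dec-9-en-3-ol; 4 7-bromohept-1-ene (3 equiv)
Product: 5 (3S,9Z)-15-bromopentadec-9-en-3-ol
Conditions: cyclometalated Ru–NHC nitrato catalyst (Z-selective, 2 mol%), THF, 35 °C, static vacuum; SiO2, then AgNO3–SiO2 chromatography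
Reagents that add atoms: none
Why: Z-selective olefin cross-metathesis of two unhindered terminal alkenes, in which the side-bound ruthenacyclobutane of the cyclometalated catalyst forces both substituents to the same face and should give the Z-alkene under kinetic control; the remote hydroxyl and primary bromide are tolerated, excess 4 favours the cross product, and the polar diol and non-polar dibromide homodimers separate easily.

**Step 3**
Reactants: 6 3,5-dihydroxybenzaldehyde
Product: 7 3,5-bis(triisopropylsilyloxy)benzaldehyde
Conditions: TIPSCl (2.4 equiv), imidazole, DMF, rt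
Reagents that add atoms: triisopropylsilyl chloride, CC(C)[Si](Cl)(C(C)C)C(C)C
Why: Imidazole-promoted silylation of phenols; TIPS ethers are chosen because they should resist the ylide, the borane and the phosphate base of later steps and fall to fluoride at the end.

**Step 4**
Reactants: 7 3,5-bis(triisopropylsilyloxy)benzaldehyde
Product: 8 1-ethenyl-3,5-bis(triisopropylsilyloxy)benzene
Conditions: Ph3PCH3Br, KOtBu, THF, 0 °C → rt
Reagents that add atoms: methyltriphenylphosphonium bromide, C[P+](c1ccccc1)(c1ccccc1)c1ccccc1.[Br-]
Why: Wittig methylenation of an aromatic aldehyde with the non-stabilised ylide, which the hindered aryl silyl ethers should survive.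

**Step 5**
Reactants: 8 1-ethenyl-3,5-bis(triisopropylsilyloxy)benzene (1.35 equiv); 5 (3S,9Z)-15-bromopentadec-9-en-3-ol (1.0 equiv)
Product: 10 (3S,9Z)-17-[3,5-bis(triisopropylsilyloxy)phenyl]heptadec-9-en-3-ol, via B-(2-arylethyl)-9-BBN 9 (not isolated)
Conditions: 8, 9-BBN (1.3 equiv), THF, 0 °C → rt; then 5, Pd(OAc)2 (4 mol%), PCy3 (8 mol%), K3PO4·H2O (1.5 equiv), THF, rt
Reagents that add atoms: none
Why: 9-BBN adds across the vinyl group of 8 by four-centre syn-addition with boron on terminal C2′ and hydrogen on benzylic C1′ to give 9; Pd(0)/PCy3 then enters the primary C3′–Br bond of 5 by SN2-type oxidative addition, the hydroxide-activated borate of 9 transfers its primary 2-arylethyl group to palladium, and reductive elimination forms the C2′–C3′ sp3–sp3 bond. The closest known reaction type is the room-temperature B-alkyl Suzuki–Miyaura coupling of alkyl-9-BBN reagents with primary alkyl bromides that carry β-hydrogens (Pd/trialkylphosphine, K3PO4·H2O), run here in one pot with the hydroboration so that the whole amounts to an anti-Markovnikov hydroalkylation of a vinylarene. No ring is closed and no stereocentre is created, so the only stereochemical demand is that C15′ (S) and the Z-configured C8′=C9′ alkene, both remote from the reacting carbons, pass through unchanged. The step needs regioselective placement of boron, secured by the aryl ring on C1′ together with the bulk of 9-BBN, and chemoselectivity for the vinylarene over the internal alkene, secured by consuming all B–H with a slight excess of 8 before 5 is added. It also needs coupling to outrun β-hydride elimination, which the bulky electron-rich PCy3 ligand at room temperature should provide, and transfer of the primary alkyl group in preference to the secondary bicyclic B–C bonds, which is inherent to 9-BBN reagents. Because no radical is formed at C3′, 6-exo cyclisation onto C8′=C9′ and 1,5-hydrogen shift from allylic C7′ cannot scramble the alkene, and the free secondary hydroxyl is inert to the trialkylborane and to the mild phosphate base.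

**Step 6**
Reactants: 10 (3S,9Z)-17-[3,5-bis(triisopropylsilyloxy)phenyl]heptadec-9-en-3-ol
Product: 11 Hansfordiol G
Conditions: TBAF (2.5 equiv), AcOH (2.5 equiv), THF, 0 °C, argon
Reagents that add atoms: none
Why: Fluoride-mediated desilylation cleaves the two aryl O–Si bonds rapidly (strong Si–F bond, phenoxide leaving group), the acetic acid buffer protects the electron-rich resorcinol from base and air, and the alkene and carbinol are not affected.

**Compound list**
1 | (S)-1,2-epoxybutane [(S)-2-ethyloxirane] | CC[C@H]1CO1 | starting material
2 | hex-5-enylmagnesium bromide (THF solution) | C=CCCCC[Mg]Br | starting material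
3 | (S)-dec-9-en-3-ol | CC[C@H](O)CCCCCC=C | intermediate
4 | 7-bromohept-1-ene | C=CCCCCCBr | starting material
5 | (3S,9Z)-15-bromopentadec-9-en-3-ol | CC[C@H](O)CCCCC/C=C\CCCCCBr | intermediate
6 | 3,5-dihydroxybenzaldehyde | O=Cc1cc(O)cc(O)c1 | starting material
7 | 3,5-bis(triisopropylsilyloxy)benzaldehyde | O=Cc1cc(O[Si](C(C)C)(C(C)C)C(C)C)cc(O[Si](C(C)C)(C(C)C)C(C)C)c1 | intermediate
8 | 1-ethenyl-3,5-bis(triisopropylsilyloxy)benzene | C=Cc1cc(O[Si](C(C)C)(C(C)C)C(C)C)cc(O[Si](C(C)C)(C(C)C)C(C)C)c1 | intermediate
9 | 9-{2-[3,5-bis(triisopropylsilyloxy)phenyl]ethyl}-9-borabicyclo[3.3.1]nonane | CC(C)[Si](Oc1cc(CCB2C3CCCC2CCC3)cc(O[Si](C(C)C)(C(C)C)C(C)C)c1)(C(C)C)C(C)C | intermediate (formed in the flask, not isolated)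
10 | (3S,9Z)-17-[3,5-bis(triisopropylsilyloxy)phenyl]heptadec-9-en-3-ol | CC[C@H](O)CCCCC/C=C\CCCCCCCc1cc(O[Si](C(C)C)(C(C)C)C(C)C)cc(O[Si](C(C)C)(C(C)C)C(C)C)c1 | intermediate
11 | Hansfordiol G, 5-[(8Z,15S)-15-hydroxyheptadec-8-en-1-yl]benzene-1,3-diol | CC[C@H](O)CCCCC/C=C\CCCCCCCc1cc(O)cc(O)c1 | target

**Totals**
Total step count: 6. Longest linear sequence: 4 steps (1 → 2 → 5 → 6, or equally 3 → 4 → 5 → 6).

**Steps most likely to fail**

First, step 2. The cross-metathesis may lose Z-selectivity through secondary metathesis of the product, may partition statistically into homodimers, and the catalyst may decompose before conversion is complete. The fallback replaces metathesis by alkyne semi-hydrogenation and sets out from 1. Opening of 1 at its CH2 with lithium hex-1-ynide and BF3·OEt2 (THF, −78 °C) should give (S)-dec-5-yn-3-ol F1. An alkyne zipper isomerisation (KH, 1,3-diaminopropane, 0 °C → rt) should move the triple bond to the free chain end and give (S)-dec-9-yn-3-ol F2; the alkoxide-bearing stereocentre is not expected to be deprotonated. The O,C-dianion of F2 (n-BuLi, 2.1 equiv, THF/DMPU) would be alkylated at carbon with excess 1,5-dibromopentane to give (S)-15-bromopentadec-9-yn-3-ol F3. Syn-hydrogenation over Lindlar catalyst (H2, quinoline, EtOAc) should then set the Z-alkene and deliver 5, where the route is rejoined.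

Second, step 5. β-Hydride elimination from the alkylpalladium intermediates, slow transmetalation of the borate, or Pd–H-mediated isomerisation of the Z-alkene may compete with C–C bond formation. The fallback is a palladium-free, copper-catalysed Grignard–alkyl bromide coupling that forms the same C2′–C3′ bond; it sets out from 8 and 5. Hydroboration of 8 to 9 followed by oxidation (NaBO3·4H2O, THF/H2O) would give 2-[3,5-bis(triisopropylsilyloxy)phenyl]ethan-1-ol F4. CBr4/PPh3 would convert it into 1-(2-bromoethyl)-3,5-bis(triisopropylsilyloxy)benzene F5, and Mg in THF into 2-[3,5-bis(triisopropylsilyloxy)phenyl]ethylmagnesium bromide F6. In parallel 5 would be silylated (TBSCl, imidazole, DMF) to (3S,9Z)-15-bromo-3-(tert-butyldimethylsilyloxy)pentadec-9-ene F7. Coupling of F6 with F7 under Li2CuCl4 catalysis (THF, −20 °C → rt) should give (3S,9Z)-3-(tert-butyldimethylsilyloxy)-17-[3,5-bis(triisopropylsilyloxy)phenyl]heptadec-9-ene F8. Excess TBAF (THF, rt) would then remove all three silyl groups and arrive at 11.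

Third, step 1. Opening of the epoxide by bromide (bromohydrin formation promoted by magnesium salts), attack at the substituted carbon, or homocoupling of the Grignard reagent may erode the yield. The fallback replaces the chiral epoxide by a racemic carbinol and an enzymatic kinetic resolution; it sets out from 4. Its Grignard reagent hept-6-enylmagnesium bromide F9 (Mg, THF) would add to propanal to give racemic dec-9-en-3-ol F10. Acylation with vinyl acetate catalysed by immobilised Candida antarctica lipase B (hexane, rt), run slightly beyond half conversion, should convert the R enantiomer into (R)-dec-9-en-3-yl acetate F11 and leave the S alcohol. That alcohol is 3; it is separated by chromatography and the route is rejoined there.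

**Further compounds**
F1 | step 2 | (S)-dec-5-yn-3-ol | CC[C@H](O)CC#CCCCC
F2 | step 2 | (S)-dec-9-yn-3-ol | CC[C@H](O)CCCCCC#C
F3 | step 2 | (S)-15-bromopentadec-9-yn-3-ol | CC[C@H](O)CCCCCC#CCCCCCBr
F4 | step 5 | 2-[3,5-bis(triisopropylsilyloxy)phenyl]ethan-1-ol | OCCc1cc(O[Si](C(C)C)(C(C)C)C(C)C)cc(O[Si](C(C)C)(C(C)C)C(C)C)c1
F5 | step 5 | 1-(2-bromoethyl)-3,5-bis(triisopropylsilyloxy)benzene | BrCCc1cc(O[Si](C(C)C)(C(C)C)C(C)C)cc(O[Si](C(C)C)(C(C)C)C(C)C)c1
F6 | step 5 | 2-[3,5-bis(triisopropylsilyloxy)phenyl]ethylmagnesium bromide | Br[Mg]CCc1cc(O[Si](C(C)C)(C(C)C)C(C)C)cc(O[Si](C(C)C)(C(C)C)C(C)C)c1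
F7 | step 5 | (3S,9Z)-15-bromo-3-(tert-butyldimethylsilyloxy)pentadec-9-ene | CC[C@H](O[Si](C)(C)C(C)(C)C)CCCCC/C=C\CCCCCBr
F8 | step 5 | (3S,9Z)-3-(tert-butyldimethylsilyloxy)-17-[3,5-bis(triisopropylsilyloxy)phenyl]heptadec-9-ene | CC[C@H](O[Si](C)(C)C(C)(C)C)CCCCC/C=C\CCCCCCCc1cc(O[Si](C(C)C)(C(C)C)C(C)C)cc(O[Si](C(C)C)(C(C)C)C(C)C)c1
F9 | step 1 | hept-6-enylmagnesium bromide | C=CCCCCC[Mg]Br
F10 | step 1 | racemic dec-9-en-3-ol | CCC(O)CCCCCC=C
F11 | step 1 | (R)-dec-9-en-3-yl acetate | CC[C@@H](OC(C)=O)CCCCCC=C
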